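I began at the late end of the autumn run, where target fell from 99.0% at 8.00 min to 73.8% at 90.0 min, with substrate read at 0% at the first of those times.

all flasks: substrate 20 mM
- winter: reagent 27 mM; run made earlier
- autumn: reagent 2400 mM; run made earlier
- epsilon: reagent 20.0 mM; time 1.5 h
- alpha: reagent 60.0 mM; time 1.5 h
- beta: reagent 200 mM; time 1.5 h
- delta: reagent 500 mM; time 1.5 h
- theta: reagent 1500 mM; time 1.5 h

| run | time / min | target / % | substrate / % |
|---|---|---|---|
| winter | 8.00 | 0 | 101.1 |
| winter | 15.0 | 2.5 | 99.9 |
| winter | 25.0 | 1.4 | 101.2 |
| winter | 50.0 | 2.6 | 96.3 |
| winter | 90.0 | 32.2 | 63.8 |
| autumn | 8.00 | 99.0 | 0 |
| autumn | 25.0 | 92.2 | 1.7 |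
| autumn | 40.0 | 88.3 | 1.8 |
| autumn | 60.0 | 84.8 | 0.1 |
| autumn | 90.0 | 73.8 | 1.5 |

(standard deviation of a reading: 1 percentage point)

- amount of target at the end, in percent of the substrate charged for epsilon, alpha, beta, delta, theta, in this order
- the shape of the row from first to last (falls, then rises / hardly changes / rises all the way / rises, then falls / falls all the way)

- "hardly changes" means that all values lie within two and a half points (for a concentration: within two and a half percent of the largest)

From that fall I reckoned one quantity:

life = time between the two readings / ln(first reading / last reading) = 279 min

This life of the target, the first-order time in which target shrinks by a factor of e once substrate has stopped feeding it, is the top rung of my ladder. I held it equal in every flask, and that was my own choice. The winter run had 88.9 times less reagent than the autumn run, yet its target and substrate readings add up to 96.0% at 90.0 min, so some loss seems to persist in the winter run too.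

The lower rungs come from the winter run, which reached 32.2% target at 90.0 min after a long lag. I took the time of that stage to scale inversely with reagent:

rise time = 90.0 min × 27 mM / c(reagent)

This gives 1.62 min for theta, 12.2 min for beta and 40.5 min for alpha, all shorter than 1.5 h. Epsilon, at 122 min, takes longer than 1.5 h, so I expected it to stop on the way up with little target. In alpha, beta and theta I counted the substrate as wholly turned to target at the rise time, which was an estimate, and let target age for the time that remains:

end target = exp(−(time − rise time) / life)

That gives 83.8% for alpha, 75.7% for beta and 72.9% for theta.

The forecast read 8%, 96%, 96%, 92% and 82%, shape rises, then falls, on the ground “I assume this is proportional to reagent”. Its theta stood higher than mine.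

The flasks gave 10.3%, 85.7%, 77.9%, 76.1% and 75.3%, shape rises, then falls.

    substrate + reagent + target → 2 target (k = 146 /M²/min)
    substrate + reagent → target (k = 0.00253 /M/min)
    target → over-reaction product (k = 0.00321 /min)

The turning of target into over-reaction product is the largest single effect on the change of the outcome from alpha to theta: that change is −10 percentage points with the step and 0.26 points without it. The life of 279 min, run over the 88.4 min after theta's rise, leaves 72.9%, against the 75.3% the flask shows. In alpha the same life, run over 49.5 min, leaves 83.8%, and alpha stands at 85.7%.

The earlier runs and the new flask are calculated for substances that don't exist, noise included.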